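The route rests on cutting the 2H-pyran ring (O1–C2–C3=C4–C4a–C8a; ring A = ketone-bearing resorcinol ring, ring B = catechol ring) at C4–C4a and C3–C2. This is a formal hetero-[4+2] between the aryloxocarbenium unit C4a=C8a–O1=C2 and a two-carbon enol ether. The key step exploits the ring B ether oxygen O1 and the single free ortho carbon C4a. An α-chloro ether, made from an aryl enol ether of the fully assembled, silyl-protected dihydrochalcone, is ionised under chiral-anion control. Trimethyl(vinyloxy)silane adds to C2, setting the stereocentre, and the ring closes onto C4a with loss of water. Isomerisation, cross-metathesis and desilylation finish the side chain.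

Key step: step 7

Remark: chromene numbering is used for the bicyclic core (O1, C2 quaternary, C3, C4, C4a, C5 bearing the propanone chain, C8 oxygenated, C8a); TBS = tert-butyldimethylsilyl, TIPS = triisopropylsilyl.
Remark: 3-(benzyloxy)-4-hydroxybenzaldehyde, hex-1-en-5-yne and trimethyl(vinyloxy)silane are assumed to be purchased.

Step 1
Reactants: 1 1-(2,4-dihydroxyphenyl)ethan-1-one
Product: 2 1-[2,4-bis(TBS-oxy)phenyl]ethan-1-one
Conditions: TBSCl (2.5 equiv), imidazole, DMAP (cat.), DMF, 40 °C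
Reagents that add atoms: tert-butyldimethylsilyl chloride (TBSCl), CC(C)(C)[Si](C)(C)Cl
Why: Imidazole-promoted O-silylation of both phenols (the chelated 2-hydroxyl needs the excess reagent) installs groups that should survive every later step and leave with fluoride at the end.

Step 2
Reactants: 3 3-(benzyloxy)-4-hydroxybenzaldehyde
Product: 4 3-(benzyloxy)-4-(TIPS-oxy)benzaldehyde
Conditions: TIPSCl, imidazole, DMF, 23 °C
Reagents that add atoms: triisopropylsilyl chloride (TIPSCl), CC(C)[Si](Cl)(C(C)C)C(C)C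
Why: O-silylation of the only free hydroxyl fixes which catechol oxygen will later become O1 (the benzylated one), and the bulky TIPS group should not migrate under the neutral or weakly basic conditions used while that oxygen is free.

Step 3
Reactants: 2 1-[2,4-bis(TBS-oxy)phenyl]ethan-1-one; 4 3-(benzyloxy)-4-(TIPS-oxy)benzaldehyde
Product: 7 (E)-3-[3-(benzyloxy)-4-(TIPS-oxy)phenyl]-1-[2,4-bis(TBS-oxy)phenyl]prop-2-en-1-one, via aldol adduct 5 (not isolated), via mesylate 6 (not isolated)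
Conditions: LiN(SiMe3)2, THF, −78 °C; 4; then MsCl, Et3N, −78 → 23 °C
Reagents that add atoms: none
Why: Crossed aldol addition of the lithium enolate to the non-enolisable aldehyde, followed by mesylation and E1cB elimination (aldol condensation), should give the thermodynamically preferred (E)-enone without the hydroxide that would cleave aryl silyl ethers.

Step 4
Reactants: 7 (E)-3-[3-(benzyloxy)-4-(TIPS-oxy)phenyl]-1-[2,4-bis(TBS-oxy)phenyl]prop-2-en-1-one
Product: 8 1-[2,4-bis(TBS-oxy)phenyl]-3-[3-hydroxy-4-(TIPS-oxy)phenyl]propan-1-one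
Conditions: H2 (1 atm), Pd/C, EtOAc, 23 °C
Reagents that add atoms: none
Why: Heterogeneous hydrogenation should saturate the enone C=C and hydrogenolyse the benzyl ether in one operation while the aryl ketone and silyl ethers survive, unveiling only the ring B hydroxyl that becomes O1.

Step 5
Reactants: 9 hex-1-en-5-yne
Product: 10 2-(hexa-1,5-dien-2-yl)-4,4,5,5-tetramethyl-1,3,2-dioxaborolane
Conditions: B2pin2, MeOH, (SIMes)CuCl (5 mol %), NaOt-Bu (5 mol %), THF, −15 → 23 °C
Reagents that add atoms: bis(pinacolato)diboron (B2pin2), CC1(C)OB(OC1(C)C)B1OC(C)(C)C(C)(C)O1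
Why: Copper-catalysed Markovnikov protoboration of the terminal alkyne (borylcupration with boron at the internal carbon, then protonation by methanol) should leave the unactivated alkene untouched, and any linear isomer is removed by chromatography.

Step 6
Reactants: 8 1-[2,4-bis(TBS-oxy)phenyl]-3-[3-hydroxy-4-(TIPS-oxy)phenyl]propan-1-one; 10 2-(hexa-1,5-dien-2-yl)-4,4,5,5-tetramethyl-1,3,2-dioxaborolane
Product: 11 1-[2,4-bis(TBS-oxy)phenyl]-3-[3-(hexa-1,5-dien-2-yloxy)-4-(TIPS-oxy)phenyl]propan-1-one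
Conditions: Cu(OAc)2 (20 mol %), pyridine, 4 Å MS, CH2Cl2, O2 (1 atm), 23 °C
Reagents that add atoms: none
Why: Chan–Lam oxidative C–O coupling of the phenol with the 1-substituted alkenylboronate (as practised with isopropenylboronates) runs at room temperature under weakly basic conditions, so the ketone is untouched and the neighbouring silyl group should stay in place.

Step 7
Reactants: 11 1-[2,4-bis(TBS-oxy)phenyl]-3-[3-(hexa-1,5-dien-2-yloxy)-4-(TIPS-oxy)phenyl]propan-1-one; 12 trimethyl(vinyloxy)silane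
Product: 16 1-[2,4-bis(TBS-oxy)phenyl]-3-[(2R)-2-(but-3-en-1-yl)-2-methyl-8-(TIPS-oxy)-2H-chromen-5-yl]propan-1-one, via α-chloro ether 13 (not isolated), via aldehyde 14 (not isolated), via chroman-4-ol 15 (not isolated)
Conditions: HCl (1.05 equiv, 4 M in dioxane), CH2Cl2, −78 °C; then 12 (2.5 equiv), chiral IDPi (imidodiphosphorimidate Brønsted acid with 3,3'-diaryl-BINOL units and N-triflyl groups, 5 mol %), toluene/CH2Cl2, −78 → −40 °C; then TsOH·H2O (10 mol %), 0 → 23 °C; Et3N
Reagents that add atoms: none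
Why: Proposed new method: an enantioselective oxa-Povarov-type [4+2] annulation under silylium-based asymmetric counteranion-directed catalysis, in which the silylated IDPi abstracts chloride from 13 (as Me3SiCl) to give the aryloxocarbenium ion O1=C2 paired with the confined chiral anion, the enol silane adds through its CH2 terminus to C2 (bond C3–C2), and the activated aldehyde carbon C4 of 14 is then attacked by the ring B carbon ortho to the ether oxygen (bond C4–C4a), after which acid-induced loss of water from 15 installs C3=C4. The closest known reactions are the racemic, SnCl4-mediated oxa-Povarov reaction of aryl oxocarbenium ions with alkenes and IDPi-catalysed Mukaiyama-type additions of enol silanes to aliphatic oxocarbenium ions and silylated ketones, where such confined anions differentiate small alkyl groups. The pyran ring closes by a 6-exo-trig Friedel–Crafts hydroxyalkylation (arene C4a onto the C4=O carbon), completing a stepwise inverse-demand hetero-[4+2] between the 2-oxadiene C4a=C8a–O1=C2 and the two-carbon enol ether. The C2 stereocentre is set in the C3–C2 bond formation by the chiral anion, which shields one face of the oxocarbenium ion; the sense of induction cannot be predicted with confidence, so the catalyst enantiomer that gives (R) is chosen by screening, and the C4 stereocentre of 15 disappears on dehydration. Regioselectivity needs no control because C4a is the only free position ortho to O1 (the other carries the silyloxy group at C8), ionisation towards the aryloxocarbenium ion is secured by chloride rather than an alkoxy leaving group, and the terminal alkene of the butenyl chain is placed so that it cannot close a favourable ring onto C2 or C4.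

Step 8
Reactants: 16 1-[2,4-bis(TBS-oxy)phenyl]-3-[(2R)-2-(but-3-en-1-yl)-2-methyl-8-(TIPS-oxy)-2H-chromen-5-yl]propan-1-one
Product: 17 1-[2,4-bis(TBS-oxy)phenyl]-3-[(2R)-2-[(E)-but-2-en-1-yl]-2-methyl-8-(TIPS-oxy)-2H-chromen-5-yl]propan-1-one
Conditions: Pd(dba)2 (2 mol %), P(t-Bu)3, i-PrCOCl (2 mol %), toluene, 80 °C
Reagents that add atoms: none
Why: Palladium hydride-catalysed one-position alkene isomerisation (hydropalladation then β-hydride elimination) should move the terminal double bond to the (E)-2-alkene and stop there, while the chromene C3=C4 bond cannot migrate because C2 is quaternary.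

Step 9
Reactants: 17 1-[2,4-bis(TBS-oxy)phenyl]-3-[(2R)-2-[(E)-but-2-en-1-yl]-2-methyl-8-(TIPS-oxy)-2H-chromen-5-yl]propan-1-one; 18 2-methylbut-3-en-2-ol
Product: 19 1-[2,4-bis(TBS-oxy)phenyl]-3-[(2R)-2-[(E)-4-hydroxy-4-methylpent-2-en-1-yl]-2-methyl-8-(TIPS-oxy)-2H-chromen-5-yl]propan-1-one
Conditions: second-generation Grubbs catalyst RuCl2(=CHPh)(H2IMes)(PCy3) (5 mol %), 18 (5 equiv), CH2Cl2, 40 °C
Reagents that add atoms: none
Why: Olefin cross-metathesis with the hindered, slowly homodimerising allylic alcohol should give the (E)-alkene under thermodynamic control with loss of propene, and the endocyclic cis-olefin of the chromene next to quaternary C2 is expected to be inert.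

Step 10
Reactants: 19 1-[2,4-bis(TBS-oxy)phenyl]-3-[(2R)-2-[(E)-4-hydroxy-4-methylpent-2-en-1-yl]-2-methyl-8-(TIPS-oxy)-2H-chromen-5-yl]propan-1-one
Product: 20 1-(2,4-dihydroxyphenyl)-3-[(2R)-8-hydroxy-2-[(E)-4-hydroxy-4-methylpent-2-en-1-yl]-2-methyl-2H-chromen-5-yl]propan-1-one
Conditions: Bu4NF (3.5 equiv), AcOH (3.5 equiv), THF, 0 → 23 °C
Reagents that add atoms: none
Why: Fluoride-induced cleavage of the three aryl silyl ethers under acetic acid buffering should free the phenols without exposing the tertiary allylic alcohol or the chromene to acid, and no stereocentre is touched.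

Compound list
1 | 1-(2,4-dihydroxyphenyl)ethan-1-one | CC(=O)c1ccc(O)cc1O | starting material
2 | 1-[2,4-bis(tert-butyldimethylsilyloxy)phenyl]ethan-1-one | CC(=O)c1ccc(O[Si](C)(C)C(C)(C)C)cc1O[Si](C)(C)C(C)(C)C | intermediate
3 | 3-(benzyloxy)-4-hydroxybenzaldehyde | O=Cc1ccc(O)c(OCc2ccccc2)c1 | starting material
4 | 3-(benzyloxy)-4-(triisopropylsilyloxy)benzaldehyde | O=Cc1ccc(O[Si](C(C)C)(C(C)C)C(C)C)c(OCc2ccccc2)c1 | intermediate
5 | 3-[3-(benzyloxy)-4-(TIPS-oxy)phenyl]-1-[2,4-bis(TBS-oxy)phenyl]-3-hydroxypropan-1-one (racemic aldol adduct, lithium alkoxide in the flask) | O=C(CC(O)c1ccc(O[Si](C(C)C)(C(C)C)C(C)C)c(OCc2ccccc2)c1)c1ccc(O[Si](C)(C)C(C)(C)C)cc1O[Si](C)(C)C(C)(C)C | intermediate (not isolated)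
6 | 1-[3-(benzyloxy)-4-(TIPS-oxy)phenyl]-3-[2,4-bis(TBS-oxy)phenyl]-3-oxopropyl methanesulfonate (racemic) | O=C(CC(OS(C)(=O)=O)c1ccc(O[Si](C(C)C)(C(C)C)C(C)C)c(OCc2ccccc2)c1)c1ccc(O[Si](C)(C)C(C)(C)C)cc1O[Si](C)(C)C(C)(C)C | intermediate (not isolated)
7 | (E)-3-[3-(benzyloxy)-4-(TIPS-oxy)phenyl]-1-[2,4-bis(TBS-oxy)phenyl]prop-2-en-1-one | O=C(/C=C/c1ccc(O[Si](C(C)C)(C(C)C)C(C)C)c(OCc2ccccc2)c1)c1ccc(O[Si](C)(C)C(C)(C)C)cc1O[Si](C)(C)C(C)(C)C | intermediate
8 | 1-[2,4-bis(TBS-oxy)phenyl]-3-[3-hydroxy-4-(TIPS-oxy)phenyl]propan-1-one | O=C(CCc1ccc(O[Si](C(C)C)(C(C)C)C(C)C)c(O)c1)c1ccc(O[Si](C)(C)C(C)(C)C)cc1O[Si](C)(C)C(C)(C)C | intermediate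
9 | hex-1-en-5-yne | C#CCCC=C | starting material
10 | 2-(hexa-1,5-dien-2-yl)-4,4,5,5-tetramethyl-1,3,2-dioxaborolane | C=CCCC(=C)B1OC(C)(C)C(C)(C)O1 | intermediate
11 | 1-[2,4-bis(TBS-oxy)phenyl]-3-[3-(hexa-1,5-dien-2-yloxy)-4-(TIPS-oxy)phenyl]propan-1-one | C=CCCC(=C)Oc1cc(CCC(=O)c2ccc(O[Si](C)(C)C(C)(C)C)cc2O[Si](C)(C)C(C)(C)C)ccc1O[Si](C(C)C)(C(C)C)C(C)C | intermediate
12 | trimethyl(vinyloxy)silane | C=CO[Si](C)(C)C | starting material
13 | 1-[2,4-bis(TBS-oxy)phenyl]-3-[3-(2-chlorohex-5-en-2-yloxy)-4-(TIPS-oxy)phenyl]propan-1-one (racemic α-chloro ether) | C=CCCC(C)(Cl)Oc1cc(CCC(=O)c2ccc(O[Si](C)(C)C(C)(C)C)cc2O[Si](C)(C)C(C)(C)C)ccc1O[Si](C(C)C)(C(C)C)C(C)C | intermediate (not isolated)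
14 | (R)-3-{5-[3-(2,4-bis(TBS-oxy)phenyl)-3-oxopropyl]-2-(TIPS-oxy)phenoxy}-3-methylhept-6-enal | C=CCC[C@](C)(CC=O)Oc1cc(CCC(=O)c2ccc(O[Si](C)(C)C(C)(C)C)cc2O[Si](C)(C)C(C)(C)C)ccc1O[Si](C(C)C)(C(C)C)C(C)C | intermediate (not isolated)
15 | 1-[2,4-bis(TBS-oxy)phenyl]-3-[(2R)-2-(but-3-en-1-yl)-4-hydroxy-2-methyl-8-(TIPS-oxy)chroman-5-yl]propan-1-one (both C4 epimers) | C=CCC[C@]1(C)CC(O)c2c(CCC(=O)c3ccc(O[Si](C)(C)C(C)(C)C)cc3O[Si](C)(C)C(C)(C)C)ccc(O[Si](C(C)C)(C(C)C)C(C)C)c2O1 | intermediate (not isolated)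
16 | 1-[2,4-bis(TBS-oxy)phenyl]-3-[(2R)-2-(but-3-en-1-yl)-2-methyl-8-(TIPS-oxy)-2H-chromen-5-yl]propan-1-one | C=CCC[C@]1(C)C=Cc2c(CCC(=O)c3ccc(O[Si](C)(C)C(C)(C)C)cc3O[Si](C)(C)C(C)(C)C)ccc(O[Si](C(C)C)(C(C)C)C(C)C)c2O1 | intermediate
17 | 1-[2,4-bis(TBS-oxy)phenyl]-3-[(2R)-2-[(E)-but-2-en-1-yl]-2-methyl-8-(TIPS-oxy)-2H-chromen-5-yl]propan-1-one | C/C=C/C[C@]1(C)C=Cc2c(CCC(=O)c3ccc(O[Si](C)(C)C(C)(C)C)cc3O[Si](C)(C)C(C)(C)C)ccc(O[Si](C(C)C)(C(C)C)C(C)C)c2O1 | intermediate
18 | 2-methylbut-3-en-2-ol | C=CC(C)(C)O | starting material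
19 | 1-[2,4-bis(TBS-oxy)phenyl]-3-[(2R)-2-[(E)-4-hydroxy-4-methylpent-2-en-1-yl]-2-methyl-8-(TIPS-oxy)-2H-chromen-5-yl]propan-1-one | CC(C)(O)/C=C/C[C@]1(C)C=Cc2c(CCC(=O)c3ccc(O[Si](C)(C)C(C)(C)C)cc3O[Si](C)(C)C(C)(C)C)ccc(O[Si](C(C)C)(C(C)C)C(C)C)c2O1 | intermediate
20 | 1-(2,4-dihydroxyphenyl)-3-[(2R)-8-hydroxy-2-[(E)-4-hydroxy-4-methylpent-2-en-1-yl]-2-methyl-2H-chromen-5-yl]propan-1-one | CC(C)(O)/C=C/C[C@]1(C)C=Cc2c(CCC(=O)c3ccc(O)cc3O)ccc(O)c2O1 | target

Total step count: 10. Longest linear sequence: 8 steps (steps 2, 3, 4, 6, 7, 8, 9 and 10, from 3-(benzyloxy)-4-hydroxybenzaldehyde).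

Steps most likely to fail

Step 7 (Proposed new method). The chiral ion pair may discriminate poorly between the methyl and butenyl flanks of the oxocarbenium ion. The α-chloro ether may revert to the enol ether and self-condense. Acid-induced β-elimination of the phenol from the aldehyde stage (retro-oxa-Michael) may erode enantiopurity, and ring closure at the flanked C4a may be slow. The fallback uses known chemistry and sets out from 11. HCl addition gives 13 as before, which is ionised with SnCl4 in CH2Cl2 at −78 °C in the presence of ethyl vinyl ether. This racemic oxa-Povarov annulation should give the 4-ethoxychroman F1. Treatment with TsOH removes ethanol and gives the racemic chromene F2. Preparative chromatography on a chiral stationary phase then gives 16, where the fallback rejoins the route, and leaves the (S)-enantiomer F3.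

Step 6. Copper/oxygen may oxidatively couple the electron-rich phenol, the 1-substituted alkenylboronate may protodeboronate, and coupling at the hindered hydroxyl may stall. The fallback sets out from 8 and replaces oxidative coupling by transfer alkenylation. Ruthenium-catalysed Markovnikov addition of acetic acid to 9 ([RuCl2(p-cymene)]2, P(2-furyl)3, Na2CO3, toluene) gives hexa-1,5-dien-2-yl acetate F4. Phenol 8 then exchanges with F4 under [Ir(cod)Cl]2 and Na2CO3 in toluene at 100 °C (alkoxymetalation, then β-acetate elimination) to give 11, where the fallback rejoins the route.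

Step 8. The double bond may migrate further along the chain, E/Z mixtures may form, or the catalyst may be inhibited. The fallback sets out from 16 and bypasses 17 and step 9. Cross-metathesis of 16 with 2-methylbut-2-ene (second-generation Grubbs catalyst RuCl2(=CHPh)(H2IMes)(PCy3)) gives the 4-methylpent-3-enyl chromene F5. A Schenck ene reaction with singlet oxygen (O2, tetraphenylporphyrin, visible light, CH2Cl2, 0 °C) gives the tertiary allylic hydroperoxide F6. Reduction with PPh3 gives 19, where the fallback rejoins the route; the regioselectivity of the ene step is expected to be moderate, so chromatographic purification is needed.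

Further compounds
F1 | step 7 | 1-[2,4-bis(TBS-oxy)phenyl]-3-[2-(but-3-en-1-yl)-4-ethoxy-2-methyl-8-(TIPS-oxy)chroman-5-yl]propan-1-one (racemic, both diastereomers) | C=CCCC1(C)CC(OCC)c2c(CCC(=O)c3ccc(O[Si](C)(C)C(C)(C)C)cc3O[Si](C)(C)C(C)(C)C)ccc(O[Si](C(C)C)(C(C)C)C(C)C)c2O1
F2 | step 7 | racemic 1-[2,4-bis(TBS-oxy)phenyl]-3-[2-(but-3-en-1-yl)-2-methyl-8-(TIPS-oxy)-2H-chromen-5-yl]propan-1-one | C=CCCC1(C)C=Cc2c(CCC(=O)c3ccc(O[Si](C)(C)C(C)(C)C)cc3O[Si](C)(C)C(C)(C)C)ccc(O[Si](C(C)C)(C(C)C)C(C)C)c2O1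
F3 | step 7 | 1-[2,4-bis(TBS-oxy)phenyl]-3-[(2S)-2-(but-3-en-1-yl)-2-methyl-8-(TIPS-oxy)-2H-chromen-5-yl]propan-1-one | C=CCC[C@@]1(C)C=Cc2c(CCC(=O)c3ccc(O[Si](C)(C)C(C)(C)C)cc3O[Si](C)(C)C(C)(C)C)ccc(O[Si](C(C)C)(C(C)C)C(C)C)c2O1
F4 | step 6 | hexa-1,5-dien-2-yl acetate | C=CCCC(=C)OC(C)=O
F5 | step 8 | 1-[2,4-bis(TBS-oxy)phenyl]-3-[(2R)-2-methyl-2-(4-methylpent-3-en-1-yl)-8-(TIPS-oxy)-2H-chromen-5-yl]propan-1-one | CC(C)=CCC[C@]1(C)C=Cc2c(CCC(=O)c3ccc(O[Si](C)(C)C(C)(C)C)cc3O[Si](C)(C)C(C)(C)C)ccc(O[Si](C(C)C)(C(C)C)C(C)C)c2O1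
F6 | step 8 | 1-[2,4-bis(TBS-oxy)phenyl]-3-[(2R)-2-[(E)-4-hydroperoxy-4-methylpent-2-en-1-yl]-2-methyl-8-(TIPS-oxy)-2H-chromen-5-yl]propan-1-one | CC(C)(OO)/C=C/C[C@]1(C)C=Cc2c(CCC(=O)c3ccc(O[Si](C)(C)C(C)(C)C)cc3O[Si](C)(C)C(C)(C)C)ccc(O[Si](C(C)C)(C(C)C)C(C)C)c2O1
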